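**Strategy**

Everything rests on cutting the N1–C2 bond of the pyrrole ring. C2 is an unsubstituted CH and C3 carries Cα, so C2=C3 maps onto a 1,1-disubstituted alkene on C3a and N1 onto a nitro group on C7a; the C6 chain, para to C3a on the benzene ring, is then the side chain of L-tyrosine. One palladium/CO deoxygenation of this α-substituted 2-nitrostyrene, whose diol is an acetonide and whose Cα hydroxyls are silyl ethers, should form N1–C2 and close the pyrrole ring with both stereocentres already in place. The nitrostyrene is assembled by Suzuki coupling of a tyrosine-derived 2-nitroaryl triflate with a 2-borylalkene made from prenol.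

Key step: step 15

Remark: the target SMILES is read as (S) at Cα and (R) at the oxirane carbon; the diol that precedes the oxirane must therefore be (S), because ring closure inverts that carbon.

**Route**

Step 1
Reactants: 1 L-tyrosine
Product: 2 (S)-2-hydroxy-3-(4-hydroxyphenyl)propanoic acid
Conditions: NaNO2 (1.5 equiv), 1 M H2SO4 (aq), 0 °C to rt
Reagents that add atoms: water, O
Why: Diazotisation of the α-amino acid with hydrolytic loss of nitrogen should give the α-hydroxy acid with net retention, because the neighbouring carboxylate displaces N2 first and water then opens the strained acyloxy intermediate (two inversions), so the (S) centre of the chiral pool is kept.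

Step 2
Reactants: 2 (S)-2-hydroxy-3-(4-hydroxyphenyl)propanoic acid
Product: 3 methyl (S)-2-hydroxy-3-(4-hydroxyphenyl)propanoate
Conditions: MeOH, H2SO4 (cat.), reflux
Reagents that add atoms: methanol, CO
Why: Fischer esterification converts only the carboxylic acid; phenol, secondary alcohol and the stereocentre are untouched under acid in methanol.

Step 3
Reactants: 3 methyl (S)-2-hydroxy-3-(4-hydroxyphenyl)propanoate
Product: 4 (S)-1-(4-hydroxyphenyl)-3-methylbutane-2,3-diol
Conditions: MeMgBr (5 equiv), THF, 0 °C to rt; aq NH4Cl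
Reagents that add atoms: methylmagnesium bromide, C[Mg]Br
Why: Twofold Grignard addition to the ester builds the tertiary carbinol, and because the two hydroxyls are deprotonated first the α-alkoxide cannot enolise, so C2 stays (S).

Step 4
Reactants: 4 (S)-1-(4-hydroxyphenyl)-3-methylbutane-2,3-diol
Product: 5 4-{[(4S)-2,2,5,5-tetramethyl-1,3-dioxolan-4-yl]methyl}phenol
Conditions: 2,2-dimethoxypropane, p-TsOH·H2O (cat.), acetone, rt
Reagents that add atoms: 2,2-dimethoxypropane, COC(C)(C)OC
Why: Acid-catalysed acetal exchange (acetonide formation) closes the five-membered dioxolane on the vicinal diol only, since a phenol gives no stable ketal.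

Step 5
Reactants: 5 4-{[(4S)-2,2,5,5-tetramethyl-1,3-dioxolan-4-yl]methyl}phenol
Product: 6 2-nitro-4-{[(4S)-2,2,5,5-tetramethyl-1,3-dioxolan-4-yl]methyl}phenol
Conditions: t-BuONO (3 equiv), THF, rt, open to air
Reagents that add atoms: tert-butyl nitrite, CC(C)(C)ON=O; dioxygen, O=O
Why: Radical nitration of the phenol with an alkyl nitrite (O-nitrosation, homolysis, recombination of the phenoxyl radical with NO2) is chemoselective for phenols, the blocked para position leaves only the two equivalent ortho positions, and the neutral medium spares the acetonide.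

Step 6
Reactants: 6 2-nitro-4-{[(4S)-2,2,5,5-tetramethyl-1,3-dioxolan-4-yl]methyl}phenol
Product: 7 2-nitro-4-{[(4S)-2,2,5,5-tetramethyl-1,3-dioxolan-4-yl]methyl}phenyl trifluoromethanesulfonate
Conditions: Tf2O, pyridine, CH2Cl2, 0 °C
Reagents that add atoms: trifluoromethanesulfonic anhydride, O=S(=O)(OS(=O)(=O)C(F)(F)F)C(F)(F)F
Why: O-Sulfonylation (triflation) of the acidic 2-nitrophenol is fast with an amine base and turns the former tyrosine oxygen into a leaving group for palladium.

Step 7
Reactants: 8 prenol (3-methylbut-2-en-1-ol)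
Product: 9 [(2R)-3,3-dimethyloxiran-2-yl]methanol
Conditions: Ti(OiPr)4 (10 mol%), D-(−)-diethyl tartrate (12 mol%), t-BuOOH (2 equiv, in isooctane), 4 Å MS, CH2Cl2, −20 °C
Reagents that add atoms: tert-butyl hydroperoxide, CC(C)(C)OO
Why: Sharpless asymmetric epoxidation of the primary allylic alcohol: the titanium–D-(−)-tartrate–peroxide complex delivers oxygen to one alkene face and should set the (2R) centre, the mirror image of the (2S) epoxides that L-(+)-tartrate gives in this substrate class.

Step 8
Reactants: 9 [(2R)-3,3-dimethyloxiran-2-yl]methanol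
Product: 10 (2S)-3-methyl-2-(prop-1-en-2-yl)butane-1,3-diol
Conditions: CH2=C(CH3)MgBr (3 equiv), CuI (10 mol%), THF, −30 to 0 °C; aq NH4Cl
Reagents that add atoms: prop-1-en-2-ylmagnesium bromide, C=C(C)[Mg]Br
Why: Copper-catalysed Grignard opening of the 2,3-epoxy alcohol is an SN2 attack of the alkenylcopper species at the secondary C2 and not at the fully substituted C3, so the 1,3-diol forms with inversion and the (2R) epoxide carbon becomes the (S) centre Cα.

Step 9
Reactants: 10 (2S)-3-methyl-2-(prop-1-en-2-yl)butane-1,3-diol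
Product: 11 (3S)-3-{[tert-butyl(diphenyl)silyl]oxymethyl}-2,4-dimethylpent-4-en-2-ol
Conditions: t-BuPh2SiCl, imidazole, CH2Cl2, 0 °C to rt
Reagents that add atoms: tert-butyl(chloro)diphenylsilane, CC(C)(C)[Si](Cl)(c1ccccc1)c1ccccc1
Why: Silylation with the bulky chlorosilane is selective for the primary hydroxyl because the tertiary hydroxyl does not react under imidazole catalysis.

Step 10
Reactants: 11 (3S)-3-{[tert-butyl(diphenyl)silyl]oxymethyl}-2,4-dimethylpent-4-en-2-ol
Product: 12 tert-butyl{[(2S)-3-methyl-2-(prop-1-en-2-yl)-3-(triethylsilyloxy)butyl]oxy}diphenylsilane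
Conditions: Et3SiOTf, 2,6-lutidine, CH2Cl2, −78 to 0 °C
Reagents that add atoms: triethylsilyl trifluoromethanesulfonate, CC[Si](CC)(CC)OS(=O)(=O)C(F)(F)F
Why: Silylation with the more electrophilic silyl triflate caps the hindered tertiary hydroxyl, which has to be masked so that the later β-hydroxy ketone cannot undergo retro-aldol cleavage.

Step 11
Reactants: 12 tert-butyl{[(2S)-3-methyl-2-(prop-1-en-2-yl)-3-(triethylsilyloxy)butyl]oxy}diphenylsilane
Product: 14 (3S)-3-{[tert-butyl(diphenyl)silyl]oxymethyl}-4-methyl-4-(triethylsilyloxy)pentan-2-one, via ozonide 13 (not isolated)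
Conditions: O3, CH2Cl2, −78 °C (Sudan Red 7B end point); then PPh3, −78 °C to rt
Reagents that add atoms: ozone, [O-][O+]=O
Why: Ozonolysis with reductive work-up cleaves the only alkene to the methyl ketone under neutral conditions, so the α-stereocentre and both silyl ethers should survive.

Step 12
Reactants: 14 (3S)-3-{[tert-butyl(diphenyl)silyl]oxymethyl}-4-methyl-4-(triethylsilyloxy)pentan-2-one
Product: 16 (3S)-3-{[tert-butyl(diphenyl)silyl]oxymethyl}-4-methyl-4-(triethylsilyloxy)pent-1-en-2-yl trifluoromethanesulfonate, via potassium enolate 15 (not isolated)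
Conditions: KN(SiMe3)2 (1.1 equiv), THF, −78 °C (ketone added to the base); then PhNTf2, −78 to 0 °C
Reagents that add atoms: N-phenylbis(trifluoromethanesulfonimide), O=S(=O)(N(c1ccccc1)S(=O)(=O)C(F)(F)F)C(F)(F)F
Why: Kinetic enolate formation with a bulky amide base removes a proton from the methyl group and not from the congested methine, and O-sulfonylation of that enolate (enol triflate formation) fixes the terminal alkene without touching Cα.

Step 13
Reactants: 16 (3S)-3-{[tert-butyl(diphenyl)silyl]oxymethyl}-4-methyl-4-(triethylsilyloxy)pent-1-en-2-yl trifluoromethanesulfonate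
Product: 17 tert-butyl{[(2S)-3-methyl-2-[1-(4,4,5,5-tetramethyl-1,3,2-dioxaborolan-2-yl)ethenyl]-3-(triethylsilyloxy)butyl]oxy}diphenylsilane
Conditions: B2pin2, PdCl2(PPh3)2 (3 mol%), PPh3 (6 mol%), KOPh, toluene, 50 °C
Reagents that add atoms: bis(pinacolato)diboron, CC1(C)OB(B2OC(C)(C)C(C)(C)O2)OC1(C)C
Why: Miyaura borylation of the alkenyl triflate: oxidative addition to zerovalent palladium, boron transfer from the phenoxide-activated diboron and reductive elimination give the 2-borylalkene, and the weak base does not activate the product toward homocoupling.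

Step 14
Reactants: 7 2-nitro-4-{[(4S)-2,2,5,5-tetramethyl-1,3-dioxolan-4-yl]methyl}phenyl trifluoromethanesulfonate; 17 tert-butyl{[(2S)-3-methyl-2-[1-(4,4,5,5-tetramethyl-1,3,2-dioxaborolan-2-yl)ethenyl]-3-(triethylsilyloxy)butyl]oxy}diphenylsilane
Product: 18 tert-butyl{[(2S)-3-methyl-2-[1-(2-nitro-4-{[(4S)-2,2,5,5-tetramethyl-1,3-dioxolan-4-yl]methyl}phenyl)ethenyl]-3-(triethylsilyloxy)butyl]oxy}diphenylsilane (the α-substituted 2-nitrostyrene)
Conditions: PdCl2(dppf)·CH2Cl2 (5 mol%), K3PO4, 1,4-dioxane/H2O (20:1), 80 °C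
Reagents that add atoms: none
Why: Suzuki–Miyaura coupling: the electron-poor 2-nitroaryl triflate adds readily to zerovalent palladium, and transmetalation of the alkenylboronate with reductive elimination forms the aryl–alkenyl bond without affecting either stereocentre.

Step 15
Reactants: 18 tert-butyl{[(2S)-3-methyl-2-[1-(2-nitro-4-{[(4S)-2,2,5,5-tetramethyl-1,3-dioxolan-4-yl]methyl}phenyl)ethenyl]-3-(triethylsilyloxy)butyl]oxy}diphenylsilane
Product: 19 3-[(2S)-1-{[tert-butyl(diphenyl)silyl]oxy}-3-methyl-3-(triethylsilyloxy)butan-2-yl]-6-{[(4S)-2,2,5,5-tetramethyl-1,3-dioxolan-4-yl]methyl}-1H-indole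
Conditions: Pd(OAc)2 (5 mol%), 1,10-phenanthroline (10 mol%), CO (4 atm), DMF, 90 °C
Reagents that add atoms: none
Why: CO reduces Pd(OAc)2 to a zerovalent palladium–phenanthroline complex that takes one oxygen from the nitro group as CO2 and leaves a palladium-bound nitrosoarene; its nitrogen bonds to the terminal CH2 carbon of the ortho alkene, and loss of the second oxygen as CO2 together with a hydrogen shift from C2 to N1 restores aromaticity and gives the 1H-indole. The closest known reaction type is the palladium-catalysed reductive N-heteroannulation of 2-nitrostyrenes under CO, the catalytic counterpart of the Cadogan–Sundberg cyclisation, which is established for α-alkyl-substituted 2-nitrostyrenes and gives 3-substituted indoles. The pyrrole ring closes through N1–C2 in a five-membered mode that is formally 5-endo-trig but runs as an electrocyclisation of the nitroso (or nitrenoid) styrene and is therefore not subject to the stereoelectronic barrier of a simple nucleophilic 5-endo closure. No stereocentre is formed; Cα, although allylic, and the dioxolane carbon are spectators. The step needs N1–C2 closure to outrun alkene migration into conjugation with Cα and over-reduction to the aniline, and the substrate secures this because the single alkene is held ortho to nitrogen with an unhindered terminal carbon, while the base-free, neutral medium cannot deprotonate Cα and leaves silyl ethers and acetonide alone.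

Step 16
Reactants: 19 3-[(2S)-1-{[tert-butyl(diphenyl)silyl]oxy}-3-methyl-3-(triethylsilyloxy)butan-2-yl]-6-{[(4S)-2,2,5,5-tetramethyl-1,3-dioxolan-4-yl]methyl}-1H-indole
Product: 20 (2S)-1-{3-[(2S)-1-{[tert-butyl(diphenyl)silyl]oxy}-3-hydroxy-3-methylbutan-2-yl]-1H-indol-6-yl}-3-methylbutane-2,3-diol
Conditions: AcOH/THF/H2O (3:1:1), 45 °C
Reagents that add atoms: none
Why: Acid hydrolysis in aqueous acetic acid removes the acetonide and the triethylsilyl ether, while the much more acid-stable tert-butyldiphenylsilyl ether and the 3-alkylindole should persist.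

Step 17
Reactants: 20 (2S)-1-{3-[(2S)-1-{[tert-butyl(diphenyl)silyl]oxy}-3-hydroxy-3-methylbutan-2-yl]-1H-indol-6-yl}-3-methylbutane-2,3-diol
Product: 22 (3S)-4-{[tert-butyl(diphenyl)silyl]oxy}-3-(6-{[(2R)-3,3-dimethyloxiran-2-yl]methyl}-1H-indol-3-yl)-2-methylbutan-2-ol, via secondary mesylate 21 (not isolated)
Conditions: MsCl, pyridine, CH2Cl2, 0 °C; then MeOH, K2CO3, rt
Reagents that add atoms: none
Why: Sulfonylation in pyridine picks the only secondary hydroxyl (tertiary hydroxyls and indole N–H are inert), and under carbonate the adjacent tertiary alkoxide displaces the mesylate in an intramolecular SN2 (3-exo-tet Williamson) closure with inversion, which turns the (S) carbinol carbon into the (R) oxirane carbon.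

Step 18
Reactants: 22 (3S)-4-{[tert-butyl(diphenyl)silyl]oxy}-3-(6-{[(2R)-3,3-dimethyloxiran-2-yl]methyl}-1H-indol-3-yl)-2-methylbutan-2-ol
Product: 23 (2S)-2-(6-{[(2R)-3,3-dimethyloxiran-2-yl]methyl}-1H-indol-3-yl)-3-methylbutane-1,3-diol
Conditions: Bu4NF (1 M in THF), THF, 0 °C to rt
Reagents that add atoms: none
Why: Fluoride-mediated desilylation cleaves the primary silyl ether under basic, non-acidic conditions that a trisubstituted oxirane tolerates.

Step 19
Reactants: 23 (2S)-2-(6-{[(2R)-3,3-dimethyloxiran-2-yl]methyl}-1H-indol-3-yl)-3-methylbutane-1,3-diol; 24 oleic acid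
Product: 25 (2S)-2-(6-{[(2R)-3,3-dimethyloxiran-2-yl]methyl}-1H-indol-3-yl)-3-hydroxy-3-methylbutyl (9Z)-octadec-9-enoate (target)
Conditions: EDC·HCl, DMAP (cat.), CH2Cl2, 0 °C to rt
Reagents that add atoms: none
Why: Steglich-type carbodiimide esterification acylates the primary hydroxyl in preference to the tertiary hydroxyl and the indole N–H, and its near-neutral conditions keep the oxirane and the (Z)-alkene of the acyl chain intact.

**Compound list**

1 | L-tyrosine | N[C@@H](Cc1ccc(O)cc1)C(=O)O | starting material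
2 | (S)-2-hydroxy-3-(4-hydroxyphenyl)propanoic acid | O[C@@H](Cc1ccc(O)cc1)C(=O)O | intermediate
3 | methyl (S)-2-hydroxy-3-(4-hydroxyphenyl)propanoate | COC(=O)[C@@H](O)Cc1ccc(O)cc1 | intermediate
4 | (S)-1-(4-hydroxyphenyl)-3-methylbutane-2,3-diol | CC(C)(O)[C@@H](O)Cc1ccc(O)cc1 | intermediate
5 | 4-{[(4S)-2,2,5,5-tetramethyl-1,3-dioxolan-4-yl]methyl}phenol | Oc1ccc(C[C@@H]2OC(C)(C)OC2(C)C)cc1 | intermediate
6 | 2-nitro-4-{[(4S)-2,2,5,5-tetramethyl-1,3-dioxolan-4-yl]methyl}phenol | Oc1ccc(C[C@@H]2OC(C)(C)OC2(C)C)cc1[N+](=O)[O-] | intermediate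
7 | 2-nitro-4-{[(4S)-2,2,5,5-tetramethyl-1,3-dioxolan-4-yl]methyl}phenyl trifluoromethanesulfonate | O=S(=O)(Oc1ccc(C[C@@H]2OC(C)(C)OC2(C)C)cc1[N+](=O)[O-])C(F)(F)F | intermediate
8 | prenol (3-methylbut-2-en-1-ol) | CC(C)=CCO | starting material
9 | [(2R)-3,3-dimethyloxiran-2-yl]methanol | OC[C@H]1OC1(C)C | intermediate
10 | (2S)-3-methyl-2-(prop-1-en-2-yl)butane-1,3-diol | C=C(C)[C@@H](CO)C(C)(C)O | intermediate
11 | (3S)-3-{[tert-butyl(diphenyl)silyl]oxymethyl}-2,4-dimethylpent-4-en-2-ol | C=C(C)[C@@H](CO[Si](c1ccccc1)(c1ccccc1)C(C)(C)C)C(C)(C)O | intermediate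
12 | tert-butyl{[(2S)-3-methyl-2-(prop-1-en-2-yl)-3-(triethylsilyloxy)butyl]oxy}diphenylsilane | C=C(C)[C@@H](CO[Si](c1ccccc1)(c1ccccc1)C(C)(C)C)C(C)(C)O[Si](CC)(CC)CC | intermediate
13 | ozonide of 12: 3-methyl-1,2,4-trioxolane carrying at C3 the Cα chain of 12 with unchanged configuration (both epimers at the ring carbon) | CC1(OCOO1)[C@@H](CO[Si](c2ccccc2)(c2ccccc2)C(C)(C)C)C(C)(C)O[Si](CC)(CC)CC | intermediate (not isolated)
14 | (3S)-3-{[tert-butyl(diphenyl)silyl]oxymethyl}-4-methyl-4-(triethylsilyloxy)pentan-2-one | CC(=O)[C@@H](CO[Si](c1ccccc1)(c1ccccc1)C(C)(C)C)C(C)(C)O[Si](CC)(CC)CC | intermediate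
15 | potassium enolate of 14 on the methyl side (pent-1-en-2-olate, Cα configuration unchanged) | C=C([O-])[C@@H](CO[Si](c1ccccc1)(c1ccccc1)C(C)(C)C)C(C)(C)O[Si](CC)(CC)CC.[K+] | intermediate (not isolated)
16 | (3S)-3-{[tert-butyl(diphenyl)silyl]oxymethyl}-4-methyl-4-(triethylsilyloxy)pent-1-en-2-yl trifluoromethanesulfonate | C=C(OS(=O)(=O)C(F)(F)F)[C@@H](CO[Si](c1ccccc1)(c1ccccc1)C(C)(C)C)C(C)(C)O[Si](CC)(CC)CC | intermediate
17 | tert-butyl{[(2S)-3-methyl-2-[1-(4,4,5,5-tetramethyl-1,3,2-dioxaborolan-2-yl)ethenyl]-3-(triethylsilyloxy)butyl]oxy}diphenylsilane | C=C(B1OC(C)(C)C(C)(C)O1)[C@@H](CO[Si](c2ccccc2)(c2ccccc2)C(C)(C)C)C(C)(C)O[Si](CC)(CC)CC | intermediate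
18 | tert-butyl{[(2S)-3-methyl-2-[1-(2-nitro-4-{[(4S)-2,2,5,5-tetramethyl-1,3-dioxolan-4-yl]methyl}phenyl)ethenyl]-3-(triethylsilyloxy)butyl]oxy}diphenylsilane | C=C(c1ccc(C[C@@H]2OC(C)(C)OC2(C)C)cc1[N+](=O)[O-])[C@@H](CO[Si](c1ccccc1)(c1ccccc1)C(C)(C)C)C(C)(C)O[Si](CC)(CC)CC | intermediate
19 | 3-[(2S)-1-{[tert-butyl(diphenyl)silyl]oxy}-3-methyl-3-(triethylsilyloxy)butan-2-yl]-6-{[(4S)-2,2,5,5-tetramethyl-1,3-dioxolan-4-yl]methyl}-1H-indole | CC(C)(C)[Si](c1ccccc1)(c1ccccc1)OC[C@H](c1c[nH]c2cc(C[C@@H]3OC(C)(C)OC3(C)C)ccc12)C(C)(C)O[Si](CC)(CC)CC | intermediate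
20 | (2S)-1-{3-[(2S)-1-{[tert-butyl(diphenyl)silyl]oxy}-3-hydroxy-3-methylbutan-2-yl]-1H-indol-6-yl}-3-methylbutane-2,3-diol | CC(C)(C)[Si](c1ccccc1)(c1ccccc1)OC[C@H](c1c[nH]c2cc(C[C@H](O)C(C)(C)O)ccc12)C(C)(C)O | intermediate
21 | (2S)-1-{3-[(2S)-1-{[tert-butyl(diphenyl)silyl]oxy}-3-hydroxy-3-methylbutan-2-yl]-1H-indol-6-yl}-3-hydroxy-3-methylbutan-2-yl methanesulfonate | CC(C)(C)[Si](c1ccccc1)(c1ccccc1)OC[C@H](c1c[nH]c2cc(C[C@H](OS(C)(=O)=O)C(C)(C)O)ccc12)C(C)(C)O | intermediate (not isolated)
22 | (3S)-4-{[tert-butyl(diphenyl)silyl]oxy}-3-(6-{[(2R)-3,3-dimethyloxiran-2-yl]methyl}-1H-indol-3-yl)-2-methylbutan-2-ol | CC(C)(C)[Si](c1ccccc1)(c1ccccc1)OC[C@H](c1c[nH]c2cc(C[C@H]3OC3(C)C)ccc12)C(C)(C)O | intermediate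
23 | (2S)-2-(6-{[(2R)-3,3-dimethyloxiran-2-yl]methyl}-1H-indol-3-yl)-3-methylbutane-1,3-diol | OC[C@H](c1c[nH]c2cc(C[C@H]3OC3(C)C)ccc12)C(C)(C)O | intermediate
24 | oleic acid, (9Z)-octadec-9-enoic acid | CCCCCCCC/C=C\CCCCCCCC(=O)O | starting material
25 | (2S)-2-(6-{[(2R)-3,3-dimethyloxiran-2-yl]methyl}-1H-indol-3-yl)-3-hydroxy-3-methylbutyl (9Z)-octadec-9-enoate | CCCCCCCC/C=C\CCCCCCCC(=O)OC[C@H](c1c[nH]c2cc(C[C@H]3OC3(C)C)ccc12)C(C)(C)O | target

**Step count and risks**

Total step count: 19.
Longest linear sequence: 13 steps (prenol 8 to 25, steps 7–19); the tyrosine arm (steps 1–6) joins at step 14.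

Steps most likely to fail:

Step 15. The branched, doubly silylated α-substituent may force the alkene out of the plane of the nitroarene. Ring closure would then be slow, and the nitrogen intermediate could be diverted by over-reduction to the amine, by stalling before the second deoxygenation, or by palladium hydride migration of the alkene toward Cα. The fallback takes the nitrogen through a discrete nitrene precursor. Setting out from 18, Fe powder and NH4Cl in EtOH/H2O (70 °C) should reduce the nitro group without touching the alkene and give the 2-alkenylaniline F1. Copper-catalysed diazo transfer (imidazole-1-sulfonyl azide hydrogensulfate, CuSO4 cat., K2CO3, MeOH, rt) avoids a diazonium ion that could attack the alkene and gives the aryl azide F2. Heating in toluene (110 °C), or Rh2(O2CC7H15)4 catalysis at 60 °C, expels N2; electrocyclisation of the nitrene onto the same terminal carbon with a hydrogen shift comes back to the route at 19.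

Step 14. Transmetalation from boron is slow for a congested α-branched alkenylboronate, so base-mediated S–O cleavage of the activated nitroaryl triflate and protodeboronation can overtake the coupling. The fallback changes the alkenyl partner from boron to tin and runs the coupling without base. Setting out from 16, Me3SnSnMe3, Pd(PPh3)4 and LiCl in THF (60 °C) give the alkenylstannane F3. Stille coupling of F3 with 7 (Pd(PPh3)4, CuI, CsF, DMF, 45 °C) comes back at 18.

Step 12. Proton exchange between the kinetic enolate and ketone that is not yet deprotonated can move the enolate to the methine side. That would erase the configuration at Cα or expel a silanolate by β-elimination, and slow O-sulfonylation of the hindered enolate lengthens the exposure. The fallback makes the alkenyl anion by a Shapiro reaction, which needs no enolate. Setting out from 14, condensation with 2,4,6-triisopropylbenzenesulfonohydrazide (THF, rt) gives the arylsulfonylhydrazone F4. n-BuLi (2.2 equiv, THF, −78 to 0 °C) deprotonates nitrogen and then the methyl carbon syn to it, and loss of sulfinate and N2 leaves the 2-lithioalkene. Trapping with 2-isopropoxy-4,4,5,5-tetramethyl-1,3,2-dioxaborolane at −78 °C comes back at 17, bypassing 16.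

Further compounds
F1 | step 15 | 2-[(3S)-3-{[tert-butyl(diphenyl)silyl]oxymethyl}-4-methyl-4-(triethylsilyloxy)pent-1-en-2-yl]-5-{[(4S)-2,2,5,5-tetramethyl-1,3-dioxolan-4-yl]methyl}aniline | C=C(c1ccc(C[C@@H]2OC(C)(C)OC2(C)C)cc1N)[C@@H](CO[Si](c1ccccc1)(c1ccccc1)C(C)(C)C)C(C)(C)O[Si](CC)(CC)CC
F2 | step 15 | 2-azido-1-[(3S)-3-{[tert-butyl(diphenyl)silyl]oxymethyl}-4-methyl-4-(triethylsilyloxy)pent-1-en-2-yl]-4-{[(4S)-2,2,5,5-tetramethyl-1,3-dioxolan-4-yl]methyl}benzene | C=C(c1ccc(C[C@@H]2OC(C)(C)OC2(C)C)cc1N=[N+]=[N-])[C@@H](CO[Si](c1ccccc1)(c1ccccc1)C(C)(C)C)C(C)(C)O[Si](CC)(CC)CC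
F3 | step 14 | tert-butyl{[(2S)-3-methyl-3-(triethylsilyloxy)-2-[1-(trimethylstannyl)ethenyl]butyl]oxy}diphenylsilane | C=C([Sn](C)(C)C)[C@@H](CO[Si](c1ccccc1)(c1ccccc1)C(C)(C)C)C(C)(C)O[Si](CC)(CC)CC
F4 | step 12 | N'-[(3S)-3-{[tert-butyl(diphenyl)silyl]oxymethyl}-4-methyl-4-(triethylsilyloxy)pentan-2-ylidene]-2,4,6-tri(propan-2-yl)benzenesulfonohydrazide | CC(=NNS(=O)(=O)c1c(C(C)C)cc(C(C)C)cc1C(C)C)[C@@H](CO[Si](c1ccccc1)(c1ccccc1)C(C)(C)C)C(C)(C)O[Si](CC)(CC)CC
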